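## The problem

The target **17** is a 1-aryltetralin cyclolignan. Ring A is a pentasubstituted arene (H at C5, OMe at C6, OH at C7, OMe at C8), ring B is the fused carbocycle C1–C4, and ring C is a 4-hydroxy-3-methoxyphenyl group on C1; C2 and C3 each carry CH2OH. The three contiguous stereocentres are (1R,2S,3S) in tetralin numbering, with C1/C2 and C2/C3 both trans. C1 is a diarylmethine with no adjacent activating group, so it cannot be corrected once made and must receive its absolute configuration from a reliable asymmetric step. C2 and C3 each sit next to a carboxyl-level carbon in any sensible precursor, so they can be set relative to C1 (C2 directly, C3 through C2). The C8 methoxy group flanks C1: it hinders bond formation there and puts peri strain on a pseudo-equatorial ring C, which weakens the usual thermodynamic preference for the all-trans isomer. The two free phenols make both arenes easy to oxidise (the C7 phenol is para to the benzylic C4), and the 1,4-diol can close to a tetrahydrofuran under acid; the phenols are therefore carried as benzyl ethers and the diol at the ester oxidation level. The enabling feature is that C2 and C3 are adjacent and each bears a one-carbon substituent: as esters they form a succinate unit inside ring B. The C2–C3 bond then joins two ester α-carbons, and the other four ring B atoms (C1, C8a, C4a, C4) act as the tether for a six-membered oxidative enolate coupling.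

## Retrosynthesis

**17 ⇒ 16 ⇒ 15 (no skeletal bond cut).** The phenols of **17** are unmasked last from the bis(benzyl ether) **16**, and the two CH2OH groups of **16** come from the all-trans dimethyl diester **15** by hydride reduction. This puts the sensitive phenols and the diol at the very end and turns C2 and C3 into ester α-carbons.

**15 ⇒ 13 (cut C2–C3, ring B opened).** The bond between the two ester α-carbons is cut, giving the open-chain diester **13** (forward via its bis-enolate **14**).
- Against the neighbouring cuts: a Friedel–Crafts cut at C4–C4a or C1–C8a would have to form a bond at a ring A position that is hindered or poorly activated, and a cut at C1–C2 or C3–C4 leaves the succinate relationship unused.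
- Simplification: one ring and two stereocentres are removed, and the two reacting sites are of the same kind (ester enolates), so no differentiation of the esters is needed.
- Forward demands: complete double deprotonation, a two-electron oxidant, ring closure in preference to intermolecular coupling, and C1 control of C2 with C2 control of C3.

**13 ⇒ 7 + 12 (cut C1–ring C).** The diarylmethine is cut on the side of the unhindered aryl group, giving cinnamate **7** and arylboronic acid **12**. The other cut (C1–C8a) would need a boronic acid with two ortho substituents, which transmetalates poorly and protodeboronates. The precursor **7** is achiral, so the forward step must be a catalytic asymmetric conjugate arylation that tolerates a second, saturated ester.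

**7 ⇒ 5 + 6 (cut C8a–C1).** The aryl–vinyl bond is cut to aryl bromide **5** and methyl acrylate **6**. The forward Heck reaction must cope with a bromide flanked by OMe and the propanoate chain.

**5 ⇒ 4 ⇒ 3 ⇒ 2 ⇒ 1 (cut C3=C4, then C–Br and O–Bn).** The propanoate **5** comes from cinnamate **4** by conjugate reduction, and **4** from aldehyde **3** by a Wittig reaction, so the aldehyde carbon of syringaldehyde **1** becomes C4. The bromine of **3** enters at one of the two equivalent open positions of the benzyl ether **2**. Syringaldehyde delivers ring A with all three oxygens correctly placed.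

**12 ⇒ 9 ⇒ 8.** The boronic acid comes from aryl bromide **9** by bromine–lithium exchange and borylation (via **10** and **11**), and **9** from 4-bromo-2-methoxyphenol **8** by benzylation.

## Roads not taken

**Alternative 1:** The cut is through ring A (C4a–C8a and C5–C6) together with ring B. The furan-tethered alkyne **A2**, which already holds C1, C2 and C3 in an open chain, would be heated to give an intramolecular [4+2] addition. Opening of the oxygen bridge and tautomerisation would give the phenol **A1**.
- Merits: both rings form in one reagent-free step, and no stereocentre is created in the key step. In that respect it is safer than the chosen plan, whose key step creates two.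
- Weak points: the phenol of **A1** appears at C6, whereas **17** needs OMe at C6 and OH at C7. The route therefore needs an O-methylation and then a selective cleavage of the central C7 methyl ether next to a hindered C8 methoxy group and in the presence of benzyl ethers. **A2** needs three contiguous stereocentres built in an acyclic chain that carries an acid- and oxidation-sensitive dialkoxyfuran. A terminal, unactivated alkyne is also a poor dienophile, so high temperatures and a reversible cycloaddition are to be expected.
- Comparison: the chosen plan buys ring A with the correct oxygen pattern and needs only one catalytic stereocentre before the key step. What it has to set against the pre-set stereocentres of **A2** is the argument for substrate control in step 9 and the auxiliary-based fallback.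

**Alternative 2:** The cut removes C4 as a one-carbon unit (C3–C4 and C4–C4a). The aldehyde **A4** would be α-methylenated with formaldehyde **A5** under amine catalysis, and the ring A carbon para to the free C7 phenol would then add in conjugate fashion to close ring B, giving **A3**.
- Merits: ring A needs no protecting group, the only open position para to the phenol is the correct one, C3 is an epimerisable aldehyde centre, and the conditions are mild. In protecting-group economy on ring A it is better than the chosen plan.
- Weak points: **A4** requires C1 and C2 to be set in an acyclic 3,3-diaryl system, which is the asymmetric problem of the chosen route plus one more centre. **A5** can hydroxymethylate the free phenol ring directly and can react with the product aldehyde. The methylenation–arylation sequence has no close precedent as a cascade. Ring C has to be deactivated as a sulfonate, which adds steps at both ends.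
- Comparison: the chosen key step rests on a known reaction class, whereas this cascade would have to be developed.

**Alternative 3:** The cut is at C1–C2 and C1–ring C. Under a Lewis acid, the allylsilane of **A7** would attack the ring A aldehyde to close ring B, and ionisation at C1 would then alkylate guaiacol **A8** para to its hydroxyl group, giving **A6** in one pot.
- Merits: two C–C bonds and two stereocentres form in one operation from a single C3 stereocentre, and the ring C donor is used unprotected. In bond-forming economy it is better than the chosen plan.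
- Weak points: **A8** can react para to OH or para to OMe, so regioisomers are likely. Ionisation at C1 next to C2–H can end in elimination. The vinyl group of **A6** has to be cleaved oxidatively to CH2OH in the presence of a free phenol and two electron-rich arenes, through a C2 aldehyde that can epimerise. The absolute configuration rests on a separate asymmetric synthesis of the C3 centre of **A7**.
- Comparison: the chosen plan carries both CH2OH groups as esters with no redox detour and sets the absolute configuration at C1 by a catalytic step of an established type. What it gives away is the one-pot formation of two bonds.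

Key step: step 9

Assumption: the sense of induction of the chiral diene in step 8 is taken from the accepted model for (E)-enoates. The (S,S) ligand named there is the one expected to give (3R)-**13**; if the sense proved opposite on this hindered substrate, the (R,R) ligand would be used with no other change.

## Route

Step 1
Reactants: 1 syringaldehyde (4-hydroxy-3,5-dimethoxybenzaldehyde)
Product: 2 4-(benzyloxy)-3,5-dimethoxybenzaldehyde
Conditions: BnBr (1.1 equiv), K2CO3 (1.5 equiv), DMF, 60 °C
Reagents that add atoms: benzyl bromide, BrCc1ccccc1
Why: Williamson ether synthesis at the only nucleophilic site; the benzyl ether survives bases, hydrides and the palladium and rhodium steps and is removed by hydrogenolysis at the end.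

Step 2
Reactants: 2 4-(benzyloxy)-3,5-dimethoxybenzaldehyde
Product: 3 4-(benzyloxy)-2-bromo-3,5-dimethoxybenzaldehyde
Conditions: NBS (1.05 equiv), MeCN, 40 °C, dark
Reagents that add atoms: N-bromosuccinimide, O=C1CCC(=O)N1Br
Why: Electrophilic aromatic bromination; C2 and C6 are the only open positions and are equivalent, each ortho and para to a methoxy group, and the first bromine deactivates the ring toward a second; polar solvent in the dark keeps the reaction ionic so the benzylic CH2 is spared.

Step 3
Reactants: 3 4-(benzyloxy)-2-bromo-3,5-dimethoxybenzaldehyde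
Product: 4 methyl (E)-3-[4-(benzyloxy)-2-bromo-3,5-dimethoxyphenyl]prop-2-enoate
Conditions: Ph3P=CHCO2Me (1.2 equiv), toluene, 90 °C
Reagents that add atoms: methyl (triphenylphosphoranylidene)acetate, COC(=O)C=P(c1ccccc1)(c1ccccc1)c1ccccc1
Why: Wittig olefination with a stabilised ylide gives the (E)-cinnamate; the geometry is of no consequence because the alkene is reduced in the next step.

Step 4
Reactants: 4 methyl (E)-3-[4-(benzyloxy)-2-bromo-3,5-dimethoxyphenyl]prop-2-enoate
Product: 5 methyl 3-[4-(benzyloxy)-2-bromo-3,5-dimethoxyphenyl]propanoate
Conditions: Cu(OAc)2·H2O (3 mol%), 1,2-bis(diphenylphosphino)benzene (3 mol%), (HMe2Si)2O (1.2 equiv), t-BuOH (2 equiv), toluene, rt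
Reagents that add atoms: none
Why: Copper hydride-catalysed conjugate reduction; the phosphine-ligated CuH adds 1,4 to the enoate and the copper enolate is protonated by t-BuOH, while the aryl bromide and the benzyl ether, which hydrogenation over palladium would endanger, are untouched.

Step 5
Reactants: 5 methyl 3-[4-(benzyloxy)-2-bromo-3,5-dimethoxyphenyl]propanoate; 6 methyl acrylate
Product: 7 methyl (E)-3-[3-(benzyloxy)-2,4-dimethoxy-6-(3-methoxy-3-oxopropyl)phenyl]prop-2-enoate
Conditions: Pd2(dba)3 (2 mol%), [HP(t-Bu)3]BF4 (8 mol%), Cy2NMe (1.5 equiv), dioxane, 90 °C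
Reagents that add atoms: none
Why: Mizoroki–Heck reaction; the bulky electron-rich phosphine drives oxidative addition of zerovalent palladium into the di-ortho-substituted, electron-rich bromide, and syn insertion followed by syn β-hydride elimination gives the (E)-cinnamate.

Step 6
Reactants: 8 4-bromo-2-methoxyphenol
Product: 9 1-(benzyloxy)-4-bromo-2-methoxybenzene
Conditions: BnBr (1.1 equiv), K2CO3 (1.5 equiv), acetone, reflux
Reagents that add atoms: benzyl bromide, BrCc1ccccc1
Why: Williamson ether synthesis; the same protecting group as on ring A allows one final deprotection.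

Step 7
Reactants: 9 1-(benzyloxy)-4-bromo-2-methoxybenzene
Product: 12 [4-(benzyloxy)-3-methoxyphenyl]boronic acid, via aryllithium 10 (not isolated), via lithium aryltriisopropoxyborate 11 (not isolated)
Conditions: n-BuLi (1.1 equiv), THF, −78 °C; B(OiPr)3 (1.5 equiv), −78 °C → rt; 1 M HCl
Reagents that add atoms: triisopropyl borate, CC(C)OB(OC(C)C)OC(C)C; water, O
Why: Bromine–lithium exchange at −78 °C is faster than benzylic deprotonation; the aryllithium is trapped by the borate and the ate complex is hydrolysed to the boronic acid.

Step 8
Reactants: 7 methyl (E)-3-[3-(benzyloxy)-2,4-dimethoxy-6-(3-methoxy-3-oxopropyl)phenyl]prop-2-enoate; 12 [4-(benzyloxy)-3-methoxyphenyl]boronic acid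
Product: 13 methyl (3R)-3-[3-(benzyloxy)-2,4-dimethoxy-6-(3-methoxy-3-oxopropyl)phenyl]-3-[4-(benzyloxy)-3-methoxyphenyl]propanoate
Conditions: [RhCl(C2H4)2]2 (2.5 mol%), (1S,4S)-2,5-diphenylbicyclo[2.2.2]octa-2,5-diene (5.5 mol%), 12 (2.5 equiv), Et3N (1 equiv), dioxane/H2O 10:1, 60 °C
Reagents that add atoms: none
Why: Rhodium-catalysed asymmetric conjugate arylation (Hayashi–Miyaura reaction): the aryl group passes from boron to monovalent rhodium, the chiral diene selects the enantioface of the s-cis enoate in the carborhodation that sets C1, and water protonates the rhodium enolate; Et3N in place of hydroxide spares the methyl esters and the saturated propanoate is inert.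

Step 9
Reactants: 13 methyl (3R)-3-[3-(benzyloxy)-2,4-dimethoxy-6-(3-methoxy-3-oxopropyl)phenyl]-3-[4-(benzyloxy)-3-methoxyphenyl]propanoate
Product: 15 dimethyl (1R,2S,3S)-7-(benzyloxy)-1-[4-(benzyloxy)-3-methoxyphenyl]-6,8-dimethoxy-1,2,3,4-tetrahydronaphthalene-2,3-dicarboxylate, via dilithium bis-enolate 14 (not isolated)
Conditions: LiN(iPr)2 (2.3 equiv), THF, −78 °C, 13 added slowly (0.01 M); CuCl2 (2.4 equiv, anhydrous, in DMF), −78 → 0 °C
Reagents that add atoms: none
Why: Slow addition of 13 to LiN(iPr)2 at −78 °C gives the bis-enolate 14; divalent copper (CuCl2) takes one electron from one enolate, the α-ester radical (or its copper-bound or α-chloro equivalent) is captured by the carbon of the second enolate, and a second equivalent of CuCl2 oxidises the resulting radical anion, so that the net change is loss of two electrons and formation of C2–C3. The closest known reaction type is the intramolecular oxidative coupling of α,ω-diester dienolates with CuCl2 or iodine, which gives trans-cycloalkane-1,2-dicarboxylates. Ring B closes in a 6-exo-trig mode (the attacked enolate C=C lies outside the new ring) through a chair-like array in which C8a and C4a are arene carbons. At C2 the controlling element is the C1 stereocentre: allylic 1,3-strain holds the C1–H bond in the plane of the C2 enolate, C3 can only arrive on the face that carries the tether through C8a, and the new bond therefore forms anti to ring C, which gives C1/C2 trans. At C3 the controlling element is the forming C2 centre: the two planar ester units take pseudo-equatorial, mutually anti positions in the chair-like transition state, which gives C2/C3 trans. The step needs ring closure to win over intermolecular coupling, α-chlorination and Claisen-type condensation; high dilution, complete double deprotonation before the oxidant arrives and rapid addition of a slight excess of CuCl2 at −78 °C serve this. C1 is not α to a carbonyl group and is not touched by the base.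

Step 10
Reactants: 15 dimethyl (1R,2S,3S)-7-(benzyloxy)-1-[4-(benzyloxy)-3-methoxyphenyl]-6,8-dimethoxy-1,2,3,4-tetrahydronaphthalene-2,3-dicarboxylate
Product: 16 [(1R,2S,3S)-7-(benzyloxy)-1-[4-(benzyloxy)-3-methoxyphenyl]-6,8-dimethoxy-1,2,3,4-tetrahydronaphthalene-2,3-diyl]dimethanol
Conditions: LiAlH4 (3 equiv), THF, 0 °C → rt; aqueous NaOH work-up
Reagents that add atoms: none
Why: Hydride reduction of both esters to primary alcohols; hydride addition is much faster than enolisation, so C2 and C3 keep their configuration, and the benzyl ethers are inert.

Step 11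
Reactants: 16 [(1R,2S,3S)-7-(benzyloxy)-1-[4-(benzyloxy)-3-methoxyphenyl]-6,8-dimethoxy-1,2,3,4-tetrahydronaphthalene-2,3-diyl]dimethanol
Product: 17 (6S,7S,8R)-8-(4-hydroxy-3-methoxyphenyl)-6,7-bis(hydroxymethyl)-1,3-dimethoxy-5,6,7,8-tetrahydronaphthalen-2-ol, the target, (1R,2S,3S) in tetralin numbering
Conditions: H2 (1 atm), 10% Pd/C, EtOAc/MeOH, rt
Reagents that add atoms: none
Why: Catalytic hydrogenolysis of the two aryl benzyl ethers; the C1–aryl bonds and the primary alcohols are stable, and the neutral medium avoids acid-promoted closure of the 1,4-diol to a tetrahydrofuran.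

## Compound list

1 | syringaldehyde (4-hydroxy-3,5-dimethoxybenzaldehyde) | COc1cc(C=O)cc(OC)c1O | starting material
2 | 4-(benzyloxy)-3,5-dimethoxybenzaldehyde | COc1cc(C=O)cc(OC)c1OCc1ccccc1 | intermediate
3 | 4-(benzyloxy)-2-bromo-3,5-dimethoxybenzaldehyde | COc1cc(C=O)c(Br)c(OC)c1OCc1ccccc1 | intermediate
4 | methyl (E)-3-[4-(benzyloxy)-2-bromo-3,5-dimethoxyphenyl]prop-2-enoate | COC(=O)/C=C/c1cc(OC)c(OCc2ccccc2)c(OC)c1Br | intermediate
5 | methyl 3-[4-(benzyloxy)-2-bromo-3,5-dimethoxyphenyl]propanoate | COC(=O)CCc1cc(OC)c(OCc2ccccc2)c(OC)c1Br | intermediate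
6 | methyl acrylate | C=CC(=O)OC | starting material
7 | methyl (E)-3-[3-(benzyloxy)-2,4-dimethoxy-6-(3-methoxy-3-oxopropyl)phenyl]prop-2-enoate | COC(=O)/C=C/c1c(CCC(=O)OC)cc(OC)c(OCc2ccccc2)c1OC | intermediate
8 | 4-bromo-2-methoxyphenol | COc1cc(Br)ccc1O | starting material
9 | 1-(benzyloxy)-4-bromo-2-methoxybenzene | COc1cc(Br)ccc1OCc1ccccc1 | intermediate
10 | [4-(benzyloxy)-3-methoxyphenyl]lithium (not isolated) | COc1cc([Li])ccc1OCc1ccccc1 | intermediate
11 | lithium [4-(benzyloxy)-3-methoxyphenyl]tri(propan-2-yloxy)borate (not isolated) | COc1cc([B-](OC(C)C)(OC(C)C)OC(C)C)ccc1OCc1ccccc1.[Li+] | intermediate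
12 | [4-(benzyloxy)-3-methoxyphenyl]boronic acid | COc1cc(B(O)O)ccc1OCc1ccccc1 | intermediate
13 | methyl (3R)-3-[3-(benzyloxy)-2,4-dimethoxy-6-(3-methoxy-3-oxopropyl)phenyl]-3-[4-(benzyloxy)-3-methoxyphenyl]propanoate | COc1cc([C@@H](CC(=O)OC)c2c(CCC(=O)OC)cc(OC)c(OCc3ccccc3)c2OC)ccc1OCc1ccccc1 | intermediate
14 | dilithium bis-enolate of 13, deprotonated at both ester α-carbons (C2 and C3), C1 still (R), enolate geometry not defined (not isolated) | COc1cc([C@@H](C=C([O-])OC)c2c(CC=C([O-])OC)cc(OC)c(OCc3ccccc3)c2OC)ccc1OCc1ccccc1.[Li+].[Li+] | intermediate
15 | dimethyl (1R,2S,3S)-7-(benzyloxy)-1-[4-(benzyloxy)-3-methoxyphenyl]-6,8-dimethoxy-1,2,3,4-tetrahydronaphthalene-2,3-dicarboxylate | COc1cc([C@@H]2c3c(cc(OC)c(OCc4ccccc4)c3OC)C[C@H](C(=O)OC)[C@H]2C(=O)OC)ccc1OCc1ccccc1 | intermediate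
16 | [(1R,2S,3S)-7-(benzyloxy)-1-[4-(benzyloxy)-3-methoxyphenyl]-6,8-dimethoxy-1,2,3,4-tetrahydronaphthalene-2,3-diyl]dimethanol | COc1cc([C@@H]2c3c(cc(OC)c(OCc4ccccc4)c3OC)C[C@H](CO)[C@H]2CO)ccc1OCc1ccccc1 | intermediate
17 | (6S,7S,8R)-8-(4-hydroxy-3-methoxyphenyl)-6,7-bis(hydroxymethyl)-1,3-dimethoxy-5,6,7,8-tetrahydronaphthalen-2-ol | COc1cc([C@@H]2c3c(cc(OC)c(O)c3OC)C[C@H](CO)[C@H]2CO)ccc1O | target

## Step count and least certain steps

Total step count: 11. Longest linear sequence: 9 steps (steps 1–5 and 8–11); steps 6 and 7 prepare the boronic acid.

**Step 9 (key step).**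
- What may go wrong: poor diastereocontrol at C2 or C3. The peri interaction between the C8 methoxy group and a pseudo-equatorial ring C works against the transition state favoured by allylic strain, and the second centre is controlled only through the first. Intermolecular coupling and α-chlorination can also compete at practical concentrations.
- Base equilibration is not counted on as a remedy: with a methoxy group at C8, the isomer with pseudo-axial ring C and both esters equatorial may be of similar stability to **15**.
- Fallback (auxiliary control of both new centres), from **13** back to the route at **16**: saponification of **13** (LiOH, THF/H2O) would give (3R)-3-[3-(benzyloxy)-6-(2-carboxyethyl)-2,4-dimethoxyphenyl]-3-[4-(benzyloxy)-3-methoxyphenyl]propanoic acid F1. Double acylation of (R)-4-benzyl-2-oxazolidinone through the mixed pivalic anhydride (pivaloyl chloride, Et3N, LiCl) would give the bis[(R)-4-benzyl-2-oxazolidinone] imide of this diacid F2. Oxidative coupling of its chelated bis-enolate (LiN(iPr)2, then CuCl2 or iodine) is a known, auxiliary-directed variant of the same ring closure, in which each oxazolidinone shields one face of its enolate. The (R) auxiliary is the one that directs to (2S,3S), and it is matched with the preference of C1. It would give the bis-imide of the (1R,2S,3S)-tetralin-2,3-dicarboxylic acid F3. Reduction with LiBH4 (THF/MeOH) would remove both auxiliaries and give diol **16** directly.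

**Step 8.**
- What may go wrong: slow carborhodation at a β-carbon whose aryl group has two ortho substituents. Protodeboronation of **12** would then outrun addition, with low conversion or eroded enantioselectivity; partial ester hydrolysis is a lesser concern.
- Fallback (stoichiometric auxiliary in place of the catalyst), from **5** and **9** back to the route at **13**: (S)-4-phenyl-2-oxazolidinone would be acylated with acryloyl chloride to give (S)-3-acryloyl-4-phenyl-1,3-oxazolidin-2-one F4. A Heck reaction of **5** with F4 under the conditions of step 5 would give (S)-3-[(E)-3-[3-(benzyloxy)-2,4-dimethoxy-6-(3-methoxy-3-oxopropyl)phenyl]prop-2-enoyl]-4-phenyl-1,3-oxazolidin-2-one F5. Magnesium insertion into **9** would give [4-(benzyloxy)-3-methoxyphenyl]magnesium bromide F6. Its CuBr·SMe2-mediated conjugate addition to F5 (THF, −40 °C) should occur on the chelated s-cis imide anti to the C4 phenyl group and give the (3R)-3,3-diarylpropanoyl imide F7. Methanolysis (NaOMe, MeOH, 0 °C) would release the auxiliary and give **13**.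

**Step 5.**
- What may go wrong: slow oxidative addition into the hindered, electron-rich bromide, with reduction of the C–Br bond instead of coupling.
- Fallback (change of order, so that the Heck reaction meets a bromide activated by the ortho aldehyde), from **3** back to the route at **7**: a Heck reaction of **3** with **6** would give methyl (E)-3-[3-(benzyloxy)-6-formyl-2,4-dimethoxyphenyl]prop-2-enoate F8. Reductive Knoevenagel alkylation of Meldrum's acid with F8 (L-proline cat., diethyl 2,6-dimethyl-1,4-dihydropyridine-3,5-dicarboxylate, EtOH, rt), which reduces only the alkylidene Meldrum's acid and not the cinnamate, would give methyl (E)-3-[3-(benzyloxy)-6-[(2,2-dimethyl-4,6-dioxo-1,3-dioxan-5-yl)methyl]-2,4-dimethoxyphenyl]prop-2-enoate F9. Heating in MeOH/pyridine would open the dioxanedione, decarboxylate and give **7**.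

**Step 4.**
- What may go wrong: incomplete conjugate reduction of the ortho-substituted cinnamate, or partial loss of bromine if forcing conditions become necessary.
- Fallback (no alkene is made), from **3** back to the route at **5**: reductive Knoevenagel alkylation of Meldrum's acid with **3** (same conditions as above) would give 5-{[4-(benzyloxy)-2-bromo-3,5-dimethoxyphenyl]methyl}-2,2-dimethyl-1,3-dioxane-4,6-dione F10. Heating in MeOH/pyridine would give **5**; this replaces steps 3 and 4.

## Further compounds

F1 | step 9 | (3R)-3-[3-(benzyloxy)-6-(2-carboxyethyl)-2,4-dimethoxyphenyl]-3-[4-(benzyloxy)-3-methoxyphenyl]propanoic acid | COc1cc([C@@H](CC(=O)O)c2c(CCC(=O)O)cc(OC)c(OCc3ccccc3)c2OC)ccc1OCc1ccccc1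
F2 | step 9 | bis[(R)-4-benzyl-2-oxazolidinone] imide of diacid F1 | COc1cc([C@@H](CC(=O)N2[C@H](Cc3ccccc3)COC2=O)c2c(CCC(=O)N3[C@H](Cc4ccccc4)COC3=O)cc(OC)c(OCc3ccccc3)c2OC)ccc1OCc1ccccc1
F3 | step 9 | bis[(R)-4-benzyl-2-oxazolidinone] imide of (1R,2S,3S)-7-(benzyloxy)-1-[4-(benzyloxy)-3-methoxyphenyl]-6,8-dimethoxy-1,2,3,4-tetrahydronaphthalene-2,3-dicarboxylic acid | COc1cc([C@@H]2c3c(cc(OC)c(OCc4ccccc4)c3OC)C[C@H](C(=O)N3[C@H](Cc4ccccc4)COC3=O)[C@H]2C(=O)N2[C@H](Cc3ccccc3)COC2=O)ccc1OCc1ccccc1
F4 | step 8 | (S)-3-acryloyl-4-phenyl-1,3-oxazolidin-2-one | C=CC(=O)N1[C@@H](c2ccccc2)COC1=O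
F5 | step 8 | (S)-3-[(E)-3-[3-(benzyloxy)-2,4-dimethoxy-6-(3-methoxy-3-oxopropyl)phenyl]prop-2-enoyl]-4-phenyl-1,3-oxazolidin-2-one | COC(=O)CCc1cc(OC)c(OCc2ccccc2)c(OC)c1/C=C/C(=O)N1[C@@H](c2ccccc2)COC1=O
F6 | step 8 | [4-(benzyloxy)-3-methoxyphenyl]magnesium bromide | COc1cc([Mg]Br)ccc1OCc1ccccc1
F7 | step 8 | methyl 3-[3-(benzyloxy)-2-[(1R)-1-[4-(benzyloxy)-3-methoxyphenyl]-3-oxo-3-[(4S)-2-oxo-4-phenyl-1,3-oxazolidin-3-yl]propyl]-4,6... written by structure: (3R)-3,3-diarylpropanoyl imide of (S)-4-phenyl-2-oxazolidinone with the ring A methyl propanoate chain intact | COc1cc([C@@H](CC(=O)N2[C@@H](c3ccccc3)COC2=O)c2c(CCC(=O)OC)cc(OC)c(OCc3ccccc3)c2OC)ccc1OCc1ccccc1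
F8 | step 5 | methyl (E)-3-[3-(benzyloxy)-6-formyl-2,4-dimethoxyphenyl]prop-2-enoate | COC(=O)/C=C/c1c(C=O)cc(OC)c(OCc2ccccc2)c1OC
F9 | step 5 | methyl (E)-3-[3-(benzyloxy)-6-[(2,2-dimethyl-4,6-dioxo-1,3-dioxan-5-yl)methyl]-2,4-dimethoxyphenyl]prop-2-enoate | COC(=O)/C=C/c1c(CC2C(=O)OC(C)(C)OC2=O)cc(OC)c(OCc2ccccc2)c1OC
F10 | step 4 | 5-{[4-(benzyloxy)-2-bromo-3,5-dimethoxyphenyl]methyl}-2,2-dimethyl-1,3-dioxane-4,6-dione | COc1cc(CC2C(=O)OC(C)(C)OC2=O)c(Br)c(OC)c1OCc1ccccc1
A1 | alternative 1 | all-trans 1-[4-(benzyloxy)-3-methoxyphenyl]-2,3-bis[(benzyloxy)methyl]-7,8-dimethoxytetralin-6-ol | COc1cc([C@@H]2c3c(cc(O)c(OC)c3OC)C[C@H](COCc3ccccc3)[C@H]2COCc2ccccc2)ccc1OCc1ccccc1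
A2 | alternative 1 | 2-{1-[4-(benzyloxy)-3-methoxyphenyl]-2,3-bis[(benzyloxy)methyl]hex-5-yn-1-yl}-3,4-dimethoxyfuran, configuration corresponding to C1, C2 and C3 of A1 | COc1cc([C@H](c2occ(OC)c2OC)[C@H](COCc2ccccc2)[C@@H](COCc2ccccc2)CC#C)ccc1OCc1ccccc1
A3 | alternative 2 | all-trans 2-[(benzyloxy)methyl]-7-hydroxy-6,8-dimethoxy-1-[3-methoxy-4-(tosyloxy)phenyl]tetralin-3-carbaldehyde | COc1cc([C@@H]2c3c(cc(OC)c(O)c3OC)C[C@H](C=O)[C@H]2COCc2ccccc2)ccc1OS(=O)(=O)c1ccc(C)cc1
A4 | alternative 2 | 4-{2-[(benzyloxy)methyl]-1-(3-hydroxy-2,4-dimethoxyphenyl)-4-oxobutyl}-2-methoxyphenyl 4-methylbenzenesulfonate, configuration corresponding to C1 and C2 of A3 | COc1cc([C@H](c2ccc(OC)c(O)c2OC)[C@H](COCc2ccccc2)CC=O)ccc1OS(=O)(=O)c1ccc(C)cc1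
A5 | alternative 2 | formaldehyde | C=O
A6 | alternative 3 | all-trans 7-(benzyloxy)-3-[(benzyloxy)methyl]-1-(4-hydroxy-3-methoxyphenyl)-6,8-dimethoxy-2-vinyltetralin | COc1cc([C@@H]2c3c(cc(OC)c(OCc4ccccc4)c3OC)C[C@H](COCc3ccccc3)[C@H]2C=C)ccc1O
A7 | alternative 3 | 3-(benzyloxy)-6-[(3E)-2-[(benzyloxy)methyl]-5-(trimethylsilyl)pent-3-en-1-yl]-2,4-dimethoxybenzaldehyde, configuration corresponding to C3 of A6 | O=Cc1c(C[C@H](COCc2ccccc2)/C=C/C[Si](C)(C)C)cc(OC)c(OCc2ccccc2)c1OC
A8 | alternative 3 | guaiacol (2-methoxyphenol) | COc1ccccc1O
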